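**Retrosynthetic overview**
1. Target ⇒ global hydrogenolysis of a tribenzyl ester. The malate ester C–O bond comes from SN2 attack of cesium 4-benzyl (R)-malate (from D-malic acid) on the primary iodide of the dibenzyl-protected lactone core.
2. Core ⇒ ester exchange (Me/t-Bu → H → Bn) on a saturated ω-hydroxy lactone diester ⇒ hydrogenation of a Wittig product made from a butenolide aldehyde and a C8 ylide from 8-bromooctan-1-ol.
3. Key C–C bond (CH to quaternary C): enantioselective intermolecular Mukaiyama–Michael addition of methyl 5-(triisopropylsilyloxy)furan-2-carboxylate to tert-butyl (E)-4-oxobut-2-enoate under iminium catalysis. This step sets both core stereocentres.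
4. Ring: the only ring comes from 2(5H)-furanone. It passes through silyloxyfuran → butenolide (key step) → γ-butanolide (hydrogenation), and is opened and re-closed once during saponification.

Assumption: the SMILES is read as R at all three stereocentres. The like (R,R) core is taken to be the ω-oxygenated antipode of (4S,5S)-spiculisporic acid, and that relative configuration is taken to be the one given by the syn-selective form of the key addition.

**Route**

Step 1
Reactants: 1 2(5H)-furanone
Product: 2 2-(triisopropylsilyloxy)furan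
Conditions: TIPSOTf (1.05 equiv), Et3N (1.3 equiv), CH2Cl2, 0 °C to rt, 2 h
Reagents that add atoms: triisopropylsilyl trifluoromethanesulfonate, CC(C)[Si](OS(=O)(=O)C(F)(F)F)(C(C)C)C(C)C
Why: Soft enolisation and O-silylation, in which Et3N removes the γ-proton of the silyl-activated butenolide and the dienolate is trapped on oxygen, aromatising to the silyloxyfuran.

Step 2
Reactants: 2 2-(triisopropylsilyloxy)furan
Product: 4 methyl 5-(triisopropylsilyloxy)furan-2-carboxylate, via 5-lithio-2-(triisopropylsilyloxy)furan 3 (not isolated)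
Conditions: s-BuLi (1.1 equiv), TMEDA (1.1 equiv), THF, −78 °C, 1.5 h; cannulate into ClCO2Me (3 equiv), THF, −78 to 0 °C
Reagents that add atoms: methyl chloroformate, COC(=O)Cl
Why: Ring lithiation at the only free position next to the furan oxygen (C5) followed by C-acylation, with inverse addition into excess chloroformate so that the lithiofuran cannot attack the product ester.

Step 3
Reactants: 5 2,2-dimethoxyacetaldehyde; 6 tert-butyl 2-(triphenylphosphoranylidene)acetate
Product: 7 tert-butyl (E)-4,4-dimethoxybut-2-enoate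
Conditions: CH2Cl2 (5 as 60 wt% aqueous solution), rt, 16 h
Reagents that add atoms: none
Why: Wittig olefination with a stabilised ylide, which tolerates water and gives the E-enoate.

Step 4
Reactants: 7 tert-butyl (E)-4,4-dimethoxybut-2-enoate
Product: 8 tert-butyl (E)-4-oxobut-2-enoate
Conditions: p-TsOH·H2O (10 mol%), acetone/H2O (10:1), rt
Reagents that add atoms: water, O
Why: Acid-catalysed acetal hydrolysis under conditions too mild to ionise the tert-butyl ester, with any Z-isomer equilibrating to the E-enal.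

Step 5
Reactants: 4 methyl 5-(triisopropylsilyloxy)furan-2-carboxylate; 8 tert-butyl (E)-4-oxobut-2-enoate
Product: 9 methyl (2R)-2-[(2R)-1-tert-butoxy-1,4-dioxobutan-2-yl]-5-oxo-2,5-dihydrofuran-2-carboxylate
Conditions: 8 (2 equiv), (2S,5S)-5-benzyl-2-tert-butyl-3-methylimidazolidin-4-one (20 mol%), TFA (20 mol%), H2O (2 equiv), THF, −10 °C, 24–48 h; chromatography
Reagents that add atoms: none
Why: Organocatalytic enantioselective Mukaiyama–Michael addition under iminium catalysis, in which the benzyl and tert-butyl groups of the catalyst block one face of the E-configured activated enal so that furan C5 attacks the ester-bearing carbon from the open face and sets the (R)-CH centre, while the TFA/THF medium favours the syn (like) approach that sets the (R)-quaternary centre (about 10:1 dr and 90% ee expected) and water takes up the silyl group.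

Step 6
Reactants: 10 8-bromooctan-1-ol
Product: 11 benzyl 8-bromooctyl ether
Conditions: BnOC(=NH)CCl3 (1.3 equiv), TfOH (5 mol%), cyclohexane/CH2Cl2 (2:1), 0 °C to rt
Reagents that add atoms: benzyl 2,2,2-trichloroacetimidate, N=C(OCc1ccccc1)C(Cl)(Cl)Cl
Why: Acid-catalysed trichloroacetimidate O-benzylation avoids an alkoxide, which would displace the bromide.

Step 7
Reactants: 11 benzyl 8-bromooctyl ether
Product: 12 [8-(benzyloxy)octyl]triphenylphosphonium bromide
Conditions: PPh3 (1.1 equiv), MeCN, reflux, 48 h; dry by toluene azeotrope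
Reagents that add atoms: triphenylphosphine, c1ccc(cc1)P(c1ccccc1)c1ccccc1
Why: SN2 quaternisation of PPh3 by an unhindered primary bromide, to which the benzyl ether is inert.

Step 8
Reactants: 12 [8-(benzyloxy)octyl]triphenylphosphonium bromide; 9 methyl (2R)-2-[(2R)-1-tert-butoxy-1,4-dioxobutan-2-yl]-5-oxo-2,5-dihydrofuran-2-carboxylate
Product: 14 methyl (2R)-2-[(2R,4Z)-12-(benzyloxy)-1-tert-butoxy-1-oxododec-4-en-2-yl]-5-oxo-2,5-dihydrofuran-2-carboxylate, via 8-(benzyloxy)octylidenetriphenylphosphorane 13 (not isolated)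
Conditions: 12 (1.2 equiv), NaN(SiMe3)2 (1.15 equiv), THF, −78 to 0 °C, 30 min; then 9, −78 °C, 1 h, to −20 °C
Reagents that add atoms: none
Why: Wittig olefination with a non-stabilised ylide, whose addition to the unhindered aldehyde at −78 °C outruns enolisation, attack on the hindered butenolide and attack on the esters, and whose Z/E outcome is irrelevant because the alkene is hydrogenated next.

Step 9
Reactants: 14 methyl (2R)-2-[(2R,4Z)-12-(benzyloxy)-1-tert-butoxy-1-oxododec-4-en-2-yl]-5-oxo-2,5-dihydrofuran-2-carboxylate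
Product: 15 methyl (2R)-2-[(2R)-1-tert-butoxy-12-hydroxy-1-oxododecan-2-yl]-5-oxooxolane-2-carboxylate
Conditions: H2 (1 atm), Pd/C (10 wt%), EtOAc/EtOH (1:1), rt, 16 h
Reagents that add atoms: none
Why: Heterogeneous catalytic hydrogenation saturates the chain alkene and the butenolide and hydrogenolyses the benzyl ether in one operation, without touching the esters, the lactone or either stereocentre.

Step 10
Reactants: 15 methyl (2R)-2-[(2R)-1-tert-butoxy-12-hydroxy-1-oxododecan-2-yl]-5-oxooxolane-2-carboxylate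
Product: 16 (2R)-12-hydroxy-2-[(2R)-2-(methoxycarbonyl)-5-oxooxolan-2-yl]dodecanoic acid
Conditions: TFA/CH2Cl2 (1:3), 0 °C to rt, 3 h; evaporate with toluene, use crude
Reagents that add atoms: none
Why: Acidolysis of the tert-butyl ester by alkyl–oxygen cleavage leaves the methyl ester and lactone intact and is done before any base so that the CH centre later sits next to a non-enolisable carboxylate, while any trifluoroacetate formed on the primary alcohol is cleaved in the next step.

Step 11
Reactants: 16 (2R)-12-hydroxy-2-[(2R)-2-(methoxycarbonyl)-5-oxooxolan-2-yl]dodecanoic acid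
Product: 19 (2R)-2-[(1R)-1-carboxy-11-hydroxyundecyl]-5-oxooxolane-2-carboxylic acid, via open-chain trilithium tricarboxylate 17 (not isolated), via open-chain hydroxy triacid 18 (not isolated)
Conditions: LiOH·H2O (6 equiv), THF/H2O (2:1), 0 °C to rt, 12 h; then 2 M HCl to pH 1, 50 °C, 2 h; EtOAc extraction; recrystallise (EtOAc/heptane) to shed the minor diastereomer and raise ee
Reagents that add atoms: lithium hydroxide, [Li+].[OH-]
Why: Saponification followed by acid-induced γ-lactonisation, in which only acyl–oxygen bonds are broken and re-formed and the CH centre is flanked by a carboxylate, so both configurations are retained and only the five-membered lactone can close.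

Step 12
Reactants: 19 (2R)-2-[(1R)-1-carboxy-11-hydroxyundecyl]-5-oxooxolane-2-carboxylic acid
Product: 20 benzyl (2R)-2-[(2R)-1-(benzyloxy)-12-hydroxy-1-oxododecan-2-yl]-5-oxooxolane-2-carboxylate
Conditions: BnBr (2.3 equiv), KHCO3 (3 equiv), DMF, rt, 16 h
Reagents that add atoms: benzyl bromide, BrCc1ccccc1
Why: Carboxylate O-alkylation (SN2 on benzyl bromide) is insensitive to hindrance at the quaternary acid, and bicarbonate is too weak to benzylate the alcohol or to trigger β-elimination of the lactone oxygen.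

Step 13
Reactants: 20 benzyl (2R)-2-[(2R)-1-(benzyloxy)-12-hydroxy-1-oxododecan-2-yl]-5-oxooxolane-2-carboxylate
Product: 21 benzyl (2R)-2-[(2R)-1-(benzyloxy)-12-iodo-1-oxododecan-2-yl]-5-oxooxolane-2-carboxylate
Conditions: I2 (1.3 equiv), PPh3 (1.3 equiv), imidazole (1.5 equiv), CH2Cl2, 0 °C to rt
Reagents that add atoms: iodine, II
Why: Appel-type iodination converts the primary alcohol through its alkoxyphosphonium salt under nearly neutral conditions that spare the benzyl esters and the lactone.

Step 14
Reactants: 22 (R)-malic acid (D-malic acid)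
Product: 23 2-[(4R)-2,2-dimethyl-5-oxo-1,3-dioxolan-4-yl]acetic acid
Conditions: Me2C(OMe)2 (5 equiv, neat), p-TsOH·H2O (1 mol%), rt, 3 h; recrystallise
Reagents that add atoms: 2,2-dimethoxypropane, COC(C)(C)OC
Why: Acid-catalysed transketalisation ties up the α-hydroxy acid unit selectively as the favoured five-membered dioxolanone, leaving the C4 acid free and the stereocentre untouched.

Step 15
Reactants: 23 2-[(4R)-2,2-dimethyl-5-oxo-1,3-dioxolan-4-yl]acetic acid
Product: 24 benzyl 2-[(4R)-2,2-dimethyl-5-oxo-1,3-dioxolan-4-yl]acetate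
Conditions: BnBr (1.1 equiv), KHCO3 (1.5 equiv), DMF, rt, 12 h
Reagents that add atoms: benzyl bromide, BrCc1ccccc1
Why: Carboxylate alkylation (SN2) with a base too weak to cause β-elimination to a fumarate.

Step 16
Reactants: 24 benzyl 2-[(4R)-2,2-dimethyl-5-oxo-1,3-dioxolan-4-yl]acetate
Product: 25 (2R)-4-(benzyloxy)-2-hydroxy-4-oxobutanoic acid
Conditions: 1 M HCl/THF (1:1), rt, 12 h
Reagents that add atoms: none
Why: Acid hydrolysis of the labile acyloxy ketal releases acetone far faster than the benzyl ester hydrolyses, giving the regiochemically unambiguous C1 acid with the C–O bond at the stereocentre intact.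

Step 17
Reactants: 25 (2R)-4-(benzyloxy)-2-hydroxy-4-oxobutanoic acid; 21 benzyl (2R)-2-[(2R)-1-(benzyloxy)-12-iodo-1-oxododecan-2-yl]-5-oxooxolane-2-carboxylate
Product: 27 4-benzyl 1-{(11R)-12-(benzyloxy)-11-[(2R)-2-(benzyloxycarbonyl)-5-oxooxolan-2-yl]-12-oxododecyl} (2R)-2-hydroxybutanedioate, via cesium 4-benzyl (R)-malate 26 (not isolated)
Conditions: 25 (1.3 equiv), Cs2CO3 (0.6 equiv), DMF, rt, 30 min; then 21 (1.0 equiv), rt to 35 °C, 16 h
Reagents that add atoms: none
Why: Cesium carboxylate alkylation (SN2 on the primary iodide) needs no activation of the malate carbonyl, so the free α-hydroxyl needs no protection, the malate centre cannot racemise and no free carbonate is left to harm the core.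

Step 18
Reactants: 27 4-benzyl 1-{(11R)-12-(benzyloxy)-11-[(2R)-2-(benzyloxycarbonyl)-5-oxooxolan-2-yl]-12-oxododecyl} (2R)-2-hydroxybutanedioate
Product: 28 (2R)-2-[(1R)-1-carboxy-11-{[(2R)-3-carboxy-2-hydroxypropanoyl]oxy}undecyl]-5-oxooxolane-2-carboxylic acid
Conditions: H2 (1 atm), Pd/C (10 wt%), THF, rt, 6 h; filter, evaporate
Reagents that add atoms: none
Why: Neutral catalytic hydrogenolysis removes all three benzyl esters at once, while the alkyl malate ester, the lactone and the three stereocentres are inert.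

**Compound list**
1 | 2(5H)-furanone | O=C1C=CCO1 | starting material
2 | 2-(triisopropylsilyloxy)furan | CC(C)[Si](Oc1ccco1)(C(C)C)C(C)C | intermediate
3 | 5-lithio-2-(triisopropylsilyloxy)furan | [Li]c1ccc(O[Si](C(C)C)(C(C)C)C(C)C)o1 | intermediate
4 | methyl 5-(triisopropylsilyloxy)furan-2-carboxylate | COC(=O)c1ccc(O[Si](C(C)C)(C(C)C)C(C)C)o1 | intermediate
5 | 2,2-dimethoxyacetaldehyde | COC(OC)C=O | starting material
6 | tert-butyl 2-(triphenylphosphoranylidene)acetate | CC(C)(C)OC(=O)C=P(c1ccccc1)(c1ccccc1)c1ccccc1 | starting material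
7 | tert-butyl (E)-4,4-dimethoxybut-2-enoate | COC(OC)/C=C/C(=O)OC(C)(C)C | intermediate
8 | tert-butyl (E)-4-oxobut-2-enoate | O=C/C=C/C(=O)OC(C)(C)C | intermediate
9 | methyl (2R)-2-[(2R)-1-tert-butoxy-1,4-dioxobutan-2-yl]-5-oxo-2,5-dihydrofuran-2-carboxylate | O=CC[C@@H](C(=O)OC(C)(C)C)[C@@]1(C(=O)OC)C=CC(=O)O1 | intermediate
10 | 8-bromooctan-1-ol | OCCCCCCCCBr | starting material
11 | benzyl 8-bromooctyl ether | BrCCCCCCCCOCc1ccccc1 | intermediate
12 | [8-(benzyloxy)octyl]triphenylphosphonium bromide | [Br-].C(c1ccccc1)OCCCCCCCC[P+](c1ccccc1)(c1ccccc1)c1ccccc1 | intermediate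
13 | 8-(benzyloxy)octylidenetriphenylphosphorane | C(c1ccccc1)OCCCCCCCC=P(c1ccccc1)(c1ccccc1)c1ccccc1 | intermediate
14 | methyl (2R)-2-[(2R,4Z)-12-(benzyloxy)-1-tert-butoxy-1-oxododec-4-en-2-yl]-5-oxo-2,5-dihydrofuran-2-carboxylate | C(c1ccccc1)OCCCCCCC/C=C\C[C@@H](C(=O)OC(C)(C)C)[C@@]2(C(=O)OC)C=CC(=O)O2 | intermediate
15 | methyl (2R)-2-[(2R)-1-tert-butoxy-12-hydroxy-1-oxododecan-2-yl]-5-oxooxolane-2-carboxylate | OCCCCCCCCCC[C@@H](C(=O)OC(C)(C)C)[C@@]1(C(=O)OC)CCC(=O)O1 | intermediate
16 | (2R)-12-hydroxy-2-[(2R)-2-(methoxycarbonyl)-5-oxooxolan-2-yl]dodecanoic acid | OCCCCCCCCCC[C@@H](C(=O)O)[C@@]1(C(=O)OC)CCC(=O)O1 | intermediate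
17 | trilithium (3R,4R)-3,14-dihydroxytetradecane-1,3,4-tricarboxylate | OCCCCCCCCCC[C@@H](C(=O)[O-])[C@@](O)(C(=O)[O-])CCC(=O)[O-].[Li+].[Li+].[Li+] | intermediate
18 | (3R,4R)-3,14-dihydroxytetradecane-1,3,4-tricarboxylic acid | OCCCCCCCCCC[C@@H](C(=O)O)[C@@](O)(C(=O)O)CCC(=O)O | intermediate
19 | (2R)-2-[(1R)-1-carboxy-11-hydroxyundecyl]-5-oxooxolane-2-carboxylic acid | OCCCCCCCCCC[C@@H](C(=O)O)[C@@]1(C(=O)O)CCC(=O)O1 | intermediate
20 | benzyl (2R)-2-[(2R)-1-(benzyloxy)-12-hydroxy-1-oxododecan-2-yl]-5-oxooxolane-2-carboxylate | OCCCCCCCCCC[C@@H](C(=O)OCc1ccccc1)[C@@]2(C(=O)OCc3ccccc3)CCC(=O)O2 | intermediate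
21 | benzyl (2R)-2-[(2R)-1-(benzyloxy)-12-iodo-1-oxododecan-2-yl]-5-oxooxolane-2-carboxylate | ICCCCCCCCCC[C@@H](C(=O)OCc1ccccc1)[C@@]2(C(=O)OCc3ccccc3)CCC(=O)O2 | intermediate
22 | (R)-malic acid | O=C(O)C[C@@H](O)C(=O)O | starting material
23 | 2-[(4R)-2,2-dimethyl-5-oxo-1,3-dioxolan-4-yl]acetic acid | CC1(C)O[C@H](CC(=O)O)C(=O)O1 | intermediate
24 | benzyl 2-[(4R)-2,2-dimethyl-5-oxo-1,3-dioxolan-4-yl]acetate | CC1(C)O[C@H](CC(=O)OCc2ccccc2)C(=O)O1 | intermediate
25 | (2R)-4-(benzyloxy)-2-hydroxy-4-oxobutanoic acid | O=C(OCc1ccccc1)C[C@@H](O)C(=O)O | intermediate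
26 | cesium (2R)-4-(benzyloxy)-2-hydroxy-4-oxobutanoate | O=C(OCc1ccccc1)C[C@@H](O)C(=O)[O-].[Cs+] | intermediate
27 | 4-benzyl 1-{(11R)-12-(benzyloxy)-11-[(2R)-2-(benzyloxycarbonyl)-5-oxooxolan-2-yl]-12-oxododecyl} (2R)-2-hydroxybutanedioate | O=C(OCc1ccccc1)C[C@@H](O)C(=O)OCCCCCCCCCC[C@@H](C(=O)OCc2ccccc2)[C@@]3(C(=O)OCc4ccccc4)CCC(=O)O3 | intermediate
28 | (2R)-2-[(1R)-1-carboxy-11-{[(2R)-3-carboxy-2-hydroxypropanoyl]oxy}undecyl]-5-oxooxolane-2-carboxylic acid | O=C(O)C[C@@H](O)C(=O)OCCCCCCCCCC[C@@H](C(=O)O)[C@@]1(C(=O)O)CCC(=O)O1 | target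

**Step count**
Total steps: 18.
Longest linear sequence: 11 steps (1, 2, 5, 8, 9, 10, 11, 12, 13, 17, 18).

**Three steps most likely to fail**

Risk A, step 5. Conversion is not the concern. The concern is selectivity: the syn/anti ratio depends on the co-acid and solvent, the ee is expected to be only about 90%, and remote diastereomers formed after malate attachment would be inseparable. The relative configuration should be confirmed on crystalline 19 before going further.
The fallback stops relying on the catalyst as the only source of purity and resolves classically. It sets out from 19 of insufficient dr or ee. This is dissolved in hot EtOH with 2 equiv of 1-phenylethylamine (the appropriate enantiomer for crystallising the R,R diacid) to give bis(1-phenylethanaminium) (2R)-2-[(1R)-1-carboxylato-11-hydroxyundecyl]-5-oxooxolane-2-carboxylate F1. The salt is fractionally crystallised to constant rotation. Partition between 1 M HCl and EtOAc frees the acid, and the fallback comes back to the route at 19.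

Risk B, step 8. The basic ylide may enolise the aldehyde. The enolate could then expel the stabilised furanolate (retro-Michael) or open the β-acyloxy ester.
The fallback builds the chain by olefin metathesis under neutral conditions. It sets out from 9. Methylenation with Me3SiCHN2, PPh3 and 2-propanol, catalysed by RhCl(PPh3)3 in THF at rt, gives methyl (2R)-2-[(2R)-1-tert-butoxy-1-oxopent-4-en-2-yl]-5-oxo-2,5-dihydrofuran-2-carboxylate F2. Cross-metathesis with commercial non-8-en-1-ol (3 equiv) and second-generation Hoveyda–Grubbs catalyst (5 mol%) in CH2Cl2 at 40 °C follows, and the electron-poor butenolide alkene does not take part. The product is methyl (2R)-2-[(2R,4E)-1-tert-butoxy-12-hydroxy-1-oxododec-4-en-2-yl]-5-oxo-2,5-dihydrofuran-2-carboxylate F3. Hydrogenation (H2, Pd/C, EtOAc) saturates both alkenes, and the fallback comes back to the route at 15.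

Risk C, step 17. The displacement may be slow, and prolonged contact with a carboxylate base in DMF could begin β-elimination at the core or benzyl scrambling in the malate.
The fallback reverses the polarity of the ester formation and acylates the alcohol. It sets out from 20, together with 22. Compound 22 is stirred in trifluoroacetic anhydride (0 °C to rt) and evaporated to give (3R)-2,5-dioxooxolan-3-yl trifluoroacetate F4. Alcohol 20 is treated with F4 (2.5 equiv) in CH2Cl2/THF at rt. The anhydride opens at the more electrophilic carbonyl, next to the trifluoroacetoxy group, giving the O-trifluoroacetyl malate half-ester F5. Stirring in MeOH at rt removes the trifluoroacetyl group to give the dibenzyl-protected malate half-ester F6. Hydrogenolysis (H2, Pd/C, THF) brings the fallback back to the route at 28.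

**Further compounds**
F1 | step 5 | bis(1-phenylethanaminium) (2R)-2-[(1R)-1-carboxylato-11-hydroxyundecyl]-5-oxooxolane-2-carboxylate (hand of the amine not drawn) | OCCCCCCCCCC[C@@H](C(=O)[O-])[C@@]1(C(=O)[O-])CCC(=O)O1.CC([NH3+])c1ccccc1.CC([NH3+])c1ccccc1
F2 | step 8 | methyl (2R)-2-[(2R)-1-tert-butoxy-1-oxopent-4-en-2-yl]-5-oxo-2,5-dihydrofuran-2-carboxylate | C=CC[C@@H](C(=O)OC(C)(C)C)[C@@]1(C(=O)OC)C=CC(=O)O1
F3 | step 8 | methyl (2R)-2-[(2R,4E)-1-tert-butoxy-12-hydroxy-1-oxododec-4-en-2-yl]-5-oxo-2,5-dihydrofuran-2-carboxylate | OCCCCCCC/C=C/C[C@@H](C(=O)OC(C)(C)C)[C@@]1(C(=O)OC)C=CC(=O)O1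
F4 | step 17 | (3R)-2,5-dioxooxolan-3-yl trifluoroacetate | O=C1C[C@@H](OC(=O)C(F)(F)F)C(=O)O1
F5 | step 17 | (3R)-4-({(11R)-12-(benzyloxy)-11-[(2R)-2-(benzyloxycarbonyl)-5-oxooxolan-2-yl]-12-oxododecyl}oxy)-4-oxo-3-(trifluoroacetoxy)butanoic acid | O=C(O)C[C@@H](OC(=O)C(F)(F)F)C(=O)OCCCCCCCCCC[C@@H](C(=O)OCc1ccccc1)[C@@]2(C(=O)OCc3ccccc3)CCC(=O)O2
F6 | step 17 | (3R)-4-({(11R)-12-(benzyloxy)-11-[(2R)-2-(benzyloxycarbonyl)-5-oxooxolan-2-yl]-12-oxododecyl}oxy)-3-hydroxy-4-oxobutanoic acid | O=C(O)C[C@@H](O)C(=O)OCCCCCCCCCC[C@@H](C(=O)OCc1ccccc1)[C@@]2(C(=O)OCc3ccccc3)CCC(=O)O2
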